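**Retrosynthetic overview**
1. Target 7 ⇒ aryl acetate 5 + (S)-β-butyrolactone 6. Formal insertion of the lactone into the ArO–C(O)CH3 bond makes both ester C–O bonds (aryl ester and C3 acetate) in one step; the C3 stereocentre is carried intact from 6.
2. 5 ⇒ plicatin B 4 by O-acetylation.
3. 4 ⇒ methyl p-coumarate 1 + prenyl bromide 2 by ortho-C-prenylation of the phenoxide.
4. No ring is built: the arene comes from 1, and the only ring event is opening of the oxetanone of 6 in the last step.

Assumption: the target's single stereocentre is (S) as read from the SMILES, and (S)-β-butyrolactone (≥98% ee) is bought as a catalogue chiral building block.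

**Step 1**
Reactants: 1 methyl (E)-3-(4-hydroxyphenyl)prop-2-enoate (methyl p-coumarate); 2 1-bromo-3-methylbut-2-ene (prenyl bromide)
Product: 4 plicatin B (methyl (E)-3-[4-hydroxy-3-(3-methylbut-2-en-1-yl)phenyl]prop-2-enoate), via sodium phenolate 3 (not isolated)
Conditions: NaH (1.1 equiv), toluene, 0 °C → rt, 1 h; then 2 (1.0 equiv), rt → 50 °C, 16 h
Reagents that add atoms: none
Why: Ortho-C-alkylation of an ambident phenoxide: in toluene the insoluble, tightly ion-paired sodium phenolate has its oxygen shielded by Na+, so the allylic bromide is attacked by the ortho carbon (para blocked, both ortho positions equivalent) and the dienone re-aromatises; no stereocentre is formed.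

**Step 2**
Reactants: 4 plicatin B
Product: 5 methyl (E)-3-[4-acetoxy-3-(3-methylbut-2-en-1-yl)phenyl]prop-2-enoate
Conditions: Ac2O (1.5 equiv), pyridine (2 equiv), DMAP (2 mol%), CH2Cl2, 0 °C → rt, 1 h; product dried azeotropically (toluene)
Reagents that add atoms: acetic anhydride, CC(=O)OC(C)=O
Why: Nucleophile-catalysed O-acylation of a phenol via the N-acetylpyridinium ion; the buffered basic medium leaves the prenyl alkene, enoate and methyl ester untouched and avoids acid-induced chroman formation; no stereocentre.

**Step 3**
Reactants: 5 methyl (E)-3-[4-acetoxy-3-(3-methylbut-2-en-1-yl)phenyl]prop-2-enoate; 6 (S)-β-butyrolactone ((S)-4-methyloxetan-2-one)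
Product: 7 methyl (2E)-3-[4-{[(3S)-3-(acetyloxy)butanoyl]oxy}-3-(3-methylbut-2-en-1-yl)phenyl]prop-2-enoate
Conditions: Y[N(SiMe3)2]3 (5 mol%) premixed with 4 (15 mol%) to give Y(OAr)3, toluene, 40 °C; 6 (0.95 equiv) added by syringe pump over 6 h; aq. NH4Cl work-up
Reagents that add atoms: none
Why: Proposed new method: yttrium-aryloxide-catalysed formal insertion of a β-lactone into the C(acyl)–O bond of an aryl acetate, in which the Lewis-acidic Y–OAr adds to the lactone carbonyl and opens it by acyl–oxygen cleavage (coordination–insertion, so the C3–O bond is never broken and the (S) centre of 6 is retained), the resulting secondary Y-alkoxide is then acetylated by the activated ester 5 (alkoxide-to-aryloxide exchange, downhill), releasing 7 and regenerating Y–OAr; the net isomerising addition has no co-product and is driven by about 23 kcal/mol of ring strain, slow addition of 6 keeps chain growth below acetyl transfer, and no amine base or free β-acetoxy acyl electrophile is present to trigger E1cB loss of acetate; the closest known reaction types are coordination–insertion ring-opening polymerisation of β-butyrolactone by rare-earth and zinc alkoxides/aryloxides (acyl–O cleavage with retention, with chain transfer) and rare-earth-alkoxide-catalysed transesterification of activated esters.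

**Compound list**
1 | methyl (E)-3-(4-hydroxyphenyl)prop-2-enoate (methyl p-coumarate) | COC(=O)/C=C/c1ccc(O)cc1 | starting material
2 | 1-bromo-3-methylbut-2-ene (prenyl bromide) | CC(C)=CCBr | starting material
3 | sodium 4-[(1E)-3-methoxy-3-oxoprop-1-en-1-yl]phenolate | COC(=O)/C=C/c1ccc([O-])cc1.[Na+] | intermediate
4 | plicatin B, methyl (E)-3-[4-hydroxy-3-(3-methylbut-2-en-1-yl)phenyl]prop-2-enoate | COC(=O)/C=C/c1ccc(O)c(CC=C(C)C)c1 | intermediate
5 | methyl (E)-3-[4-acetoxy-3-(3-methylbut-2-en-1-yl)phenyl]prop-2-enoate | COC(=O)/C=C/c1ccc(OC(C)=O)c(CC=C(C)C)c1 | intermediate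
6 | (S)-4-methyloxetan-2-one ((S)-β-butyrolactone) | C[C@H]1CC(=O)O1 | starting material
7 | methyl (2E)-3-[4-{[(3S)-3-(acetyloxy)butanoyl]oxy}-3-(3-methylbut-2-en-1-yl)phenyl]prop-2-enoate | COC(=O)/C=C/c1ccc(OC(=O)C[C@H](C)OC(C)=O)c(CC=C(C)C)c1 | target

**Totals**
Total step count: 3. Longest linear sequence: 3 (1 → 4 → 5 → 7).

**Steps most likely to fail**

Step 3 (the proposed insertion) is the most likely to fail. The electron-poor, ortho-substituted aryloxide may insert 6 slowly. The product aryl ester can compete with 5 as acyl donor and give oligo(3-hydroxybutanoate) aryl esters. Base-induced loss of acetate to the aryl crotonate is also possible. If acetyl transfer from 5 is only a few-fold faster than from 7, expect roughly 60–70% of 7 with recoverable 5; a bulkier ancillary ligand on yttrium should improve this. The fallback uses known chemistry, sets out from 4 and comes back at 7. Commercial (S)-3-hydroxybutanoic acid is O-acetylated with neat acetyl chloride (0 °C → rt, aqueous work-up) to (S)-3-acetoxybutanoic acid F1. This acid is esterified with phenol 4 under Steglich conditions (DCC, 5 mol% DMAP, CH2Cl2, 0 °C) to give 7. Low temperature and low DMAP loading limit elimination of acetate.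

Step 1 is the next most likely to fail. O-prenylation and 3,5-diprenylation compete, and the yield is expected to be only about 40–50%. The fallback sets out from 1 and comes back at 4. Williamson O-allylation (allyl bromide, K2CO3, acetone, reflux) gives methyl (E)-3-[4-(prop-2-en-1-yloxy)phenyl]prop-2-enoate F2. Aromatic Claisen rearrangement (N,N-diethylaniline, 190 °C) gives methyl (E)-3-[4-hydroxy-3-(prop-2-en-1-yl)phenyl]prop-2-enoate F3. Cross-metathesis of F3 with excess 2-methylbut-2-ene (Grubbs II, 3 mol%, CH2Cl2, 40 °C, sealed) converts the allyl group into prenyl and delivers 4.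

Step 2 is the least risky of the three. Its weak point is the free o-prenylphenol 4, which can cyclise to the 2,2-dimethylchroman on acidic silica or during acidic work-up before it is capped. The fallback never handles free 4; it sets out from 1 and comes back at 5. Pd-catalysed decarboxylative O-tert-prenylation (tert-butyl 2-methylbut-3-en-2-yl carbonate, Pd(PPh3)4 2 mol%, THF, 0 °C) gives methyl (E)-3-{4-[(2-methylbut-3-en-2-yl)oxy]phenyl}prop-2-enoate F4. Heating F4 in acetic anhydride with sodium acetate (140 °C) effects the aromatic Claisen rearrangement to the ortho-prenyl phenol, which is acetylated as it forms, giving 5 directly.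

**Further compounds**
F1 | step 3 | (S)-3-acetoxybutanoic acid | OC(=O)C[C@H](C)OC(C)=O
F2 | step 1 | methyl (E)-3-[4-(prop-2-en-1-yloxy)phenyl]prop-2-enoate | COC(=O)/C=C/c1ccc(OCC=C)cc1
F3 | step 1 | methyl (E)-3-[4-hydroxy-3-(prop-2-en-1-yl)phenyl]prop-2-enoate | COC(=O)/C=C/c1ccc(O)c(CC=C)c1
F4 | step 2 | methyl (E)-3-{4-[(2-methylbut-3-en-2-yl)oxy]phenyl}prop-2-enoate | COC(=O)/C=C/c1ccc(OC(C)(C)C=C)cc1
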